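Count the ligand. You want a quick number for this flask at 6.0 h, and your hunch blames a lack of incoming ligand, which at 0.600 equivalents is the limiting reagent.

the same everywhere: starting complex 1.4 M

| run | incoming ligand | remark | time |
|---|---|---|---|
| eta | 0.84 M | the very flask that is asked about, followed so far |  |
| flask | 0.840 M |  | 6.0 h |

- eta (time / min: complex with four exchanged / %, complex with one exchanged / %): 4.00: 2.1, 25.1; 10.0: 3.6, 22.8; 20.0: 4.3, 22.2; 30.0: 4.4, 22.5; 40.0: 4.6, 22.9; 50.0: 4.6, 21.8; 60.0: 4.1, 22.4

(each reading ± 0.3 percentage points)

- the reaction counts as stopped when no species that holds the starting complex changes by six tenths of a point or more over the second half of the time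

- why nothing more happens at 6.0 h, or that something still does (the incoming ligand has run out first / forward and back rates have come level / all of the starting complex has reacted / it is still moving)
- how much complex with four exchanged there is at 6.0 h, in percent of the starting complex charged
- how much complex with one exchanged there is at 6.0 h, in percent of the starting complex charged

From 20.0 min to 60.0 min the readings scatter about level means, with complex with four exchanged at 4.40% and complex with one exchanged at 22.4%. Define f, the bound-ligand share, as the part of the ligand charge held by these two complexes: add the one-exchanged percentage to 4 times the four-exchanged percentage, then multiply by the ratio of starting complex charged to ligand charged. By my reckoning, the readings of this flask give f = 66.6%. That leaves a third of the ligand either free or held in the unread complexes with two and three exchanged, so your hunch needs those two complexes to hold that whole remainder.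

My forecast for this flask is forward and back rates have come level, with complex with four exchanged at 4.4% (3.9% to 4.9%) and complex with one exchanged at 22.4% (21.7% to 23.1%). On the cause, it says: “Free ligand therefore probably remains, which points to equilibrium, though this is an inference.”

This flask gives forward and back rates have come level, with 4.43% of complex with four exchanged and 22.4% of complex with one exchanged at 6.0 h.

    starting complex + incoming ligand ⇌ leaving ligand + complex with one exchanged (K = 1.50, k = 0.0410 M⁻¹ s⁻¹)
    complex with one exchanged + incoming ligand ⇌ leaving ligand + complex with two exchanged (K = 0.810, k = 0.0170 M⁻¹ s⁻¹)
    complex with two exchanged + incoming ligand ⇌ leaving ligand + complex with three exchanged (K = 0.560, k = 0.0680 M⁻¹ s⁻¹)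
    complex with three exchanged + incoming ligand ⇌ leaving ligand + complex with four exchanged (K = 43.0, k = 0.130 M⁻¹ s⁻¹)

In this flask, 18% of the ligand charge is still free at 6.00 h. Its f from these results is 66.8%, so the complexes with two and three exchanged hold 15.4% of the ligand charge, less than the remainder the readings left open. In the neighbour flask charged with 2.1 M of incoming ligand, f is 63.7%, and 25% of its ligand charge stays free.

(The earlier runs and the new flask are calculated with constants of no real substance, and the scatter is random.)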